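## The problem

Compound 12 is a dihydrochalcone without a stereocentre, and its difficulty lies in ring A. This benzene ring carries four contiguous substituents: the 3-phenylpropanoyl group at C1', a methoxy group at C2', the 2-hydroxybenzyl group at C3' and a free hydroxyl at C4'. A synthesis that starts from an aromatic ring must place a benzyl group between the two oxygens of a 1,3-dioxygenated arene and put the acyl group beside one of them. It must then tell the two oxygens apart, so that the one next to the ketone is methylated while the other and the ring C phenol stay free. The sensitive parts are the enolisable aryl ketone (open to over-reduction and C-alkylation), the electron-rich phenols, and the diarylmethane flanked by two ortho hydroxyls, which strong acid could close to a xanthene. With no stereocentre, the only control needed is control of position. The feature that opens a short route is that Cβ, Cα, the ketone carbon, C1', C2', C3' and the benzylic CH2 form one unbranched seven-carbon chain from ring B to ring C. Ring A is therefore a 1,7-diarylheptane-3,5-dione bridged from C3' to C1' by C4', C5' and C6', and the ring C oxygen can hold that three-carbon bridge as an ester within six-membered reach of C3'. Once ring A exists with the ketone on C1', the hydrogen bond from the C2' hydroxyl to the carbonyl makes the three phenols chemically different, which the last steps exploit.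

## Retrosynthesis

**Oxygen pattern (12 ⇐ 11 ⇐ 10 ⇐ 9).** The bonds cut are the O–methyl bond at C2' and two temporary O–benzyl bonds. In triol 9 the C2' hydroxyl is chelated to the ketone and flanked by two ortho substituents, so it is the least reactive phenol, yet it is the one to be methylated. A direct cut from 12 to 9 is therefore not available. The opposite order (methylate all three, then remove two) would cleave the chelated methyl ether first, which is the wrong one. The two ordinary phenols are therefore capped as benzyl ethers (10), the chelated phenol is methylated (11), and the benzyl groups are removed under neutral conditions (12). The forward steps need only the usual reactivity gap between free and chelated phenols and a debenzylation that spares an aryl ketone.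

**Ring A (9 ⇐ 7, through 8).** The C3'–C4' and C1'–C6' bonds are cut, which opens ring A to a linear diketone whose ring C phenol carries C4'–C6' as an (E)-3-ethoxyacryloyl ester.
- The neighbouring cuts, at the C1'–carbonyl bond or the C3'–benzyl bond, keep an aromatic ring A. They leave the 1,2,3,4-pattern to the selectivity of aromatic substitution between two near-equivalent positions.
- Cutting through the ring turns every ring position into a chain position: C1' is the central carbon of the diketone, C2' a ketone carbon, C3' an α'-methylene, and C4' arrives at the acid oxidation level. The arene then forms with both hydroxyls, the acyl group and the benzyl group in place and with no oxidation step.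
- The precursor 7 is acyclic, achiral and made of three simple pieces.
- The forward reaction must do two things. The C3' carbanion of the diketone has to take the acyl group from the ring C oxygen (giving triketone 8, not isolated). C1' of 8 then has to add to C6' with loss of the ethoxy group.

**Ester (7 ⇐ 3 + 5, through 6).** The aryl ester C–O bond is cut, giving phenolic diketone 3 and (E)-3-ethoxyacrylic acid 5, activated as its chloride 6 (not isolated). This cut is preferred to building the diketone on a preformed aryl ester, because the ester would not survive the strongly basic chain assembly. The forward step needs acylation of a phenol in the presence of a chelated β-diketone enol. Acid 5 comes from commercial ester 4 by hydrolysis.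

**Chain (3 ⇐ 1 + 2).** The C1'–C2' bond is cut as a crossed Claisen acylation. Lactone 2 supplies ring C, the benzylic CH2, C3' and C2' in one piece, and its leaving group is the very phenol needed for the next step, so no protecting group is required. Ketone 1 supplies ring B, Cβ, Cα, the ketone carbon and C1'. The forward step needs the methyl-side enolate of 1 and enough of it to absorb the acidity of the product.

## Roads not taken

**Alternative 1:** The two bonds to the carbonyl carbon are cut, giving aryl iodide A2, carbon monoxide A4 and phenylacetylene A3. The forward key step is a palladium-catalysed carbonylative Sonogashira coupling to alkynone A1.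
- Merits: this is established chemistry, which the chosen plan cannot claim for its key step. The endgame is also shorter: one hydrogenation of A1 would saturate the triple bond and remove both benzyl ethers to give 12, against three steps after the ring closure in the chosen plan.
- Weak points: A2 must already carry all four ring A substituents, so the real problem is moved into its preparation rather than solved. The two oxygens flanking the benzyl group differ only in their alkyl groups. The iodine must enter ortho to the methoxy group and not ortho to the benzyloxy group, two positions of nearly equal electron density. Direct, non-carbonylative coupling is a known competitor for electron-rich, ortho-substituted aryl iodides.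
- Comparison: the chosen plan sets against this a ring construction in which position is fixed by chain connectivity and a tether, and oxygen differentiation that comes from chelation.

**Alternative 2:** The C2'–C3' and C4'–C5' bonds are cut, giving cyclobutenone A6 and siloxyalkyne A7. The forward key step is a thermal Danheiser benzannulation to the monosilylated 2-benzylresorcinol A5.
- Merits: the cascade is known, neutral and regiospecific. It delivers the benzyl group between two oxygens that are already differentiated, which the chosen plan achieves only after ring formation.
- Weak points: A5 has no carbon at C1'. The acyl chain would still have to be added by O-acylation and Fries shift, followed by methylation, desilylation and debenzylation. That is five operations after the key step instead of three. A6 is volatile and prone to polymerise, and A7 needs a multistep ynolate-based preparation and is sensitive to moisture.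
- Comparison: the alternative is mechanistically safer at the ring-forming step. The chosen plan is shorter overall and forms the C1'–acyl relationship in the same step as the ring.

**Alternative 3:** The C2'–C1' and C5'–C6' bonds are cut, giving the 2-benzylated ketene-acetal diene A9 and ynone A10. The forward key step is a Diels–Alder reaction followed by loss of one methoxy group and desilylation, giving A8.
- Merits: this is the most convergent of the four plans. A8 already has the C2' methyl ether and the free C4' hydroxyl, and stands one debenzylation from 12. The chosen plan spends three steps on a pattern this route gets for nothing. The regiochemistry (nucleophilic CH2 terminus to the alkyne β-carbon) is expected to be correct.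
- Weak points: A9 is a fully substituted, hydrolytically labile ketene acetal with no simple preparation from the corresponding β-keto ester. The cycloaddition must join its tetrasubstituted terminus C2' to the acyl-bearing carbon C1'. A10 is a terminal ynone prone to polymerisation and to stepwise conjugate addition.
- Comparison: the chosen plan offers bench-stable precursors made in three ordinary steps and a bond-forming sequence that does not depend on a fragile diene. It is the longer of the two after the key step.

Key step: step 4

Remark on the chemistry: 12 has no stereocentre. The β-diketones and the triketone are drawn as keto forms although they should exist largely as chelated enols. Compound 8 is formed as its lithium enolate and is racemic at its one sp3 methine.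

## Route

Step 1
Reactants: 1 4-phenylbutan-2-one; 2 3,4-dihydrocoumarin (chroman-2-one)
Product: 3 1-(2-hydroxyphenyl)-7-phenylheptane-3,5-dione
Conditions: 1 (2.2 equiv), LiN(iPr)2 (2.3 equiv), THF, −78 °C; then 2, −78 → 0 °C; 1 M HCl
Reagents that add atoms: none
Why: Kinetic deprotonation of the methyl ketone gives the less substituted lithium enolate, which opens the aryl lactone in a crossed Claisen acylation. The second equivalent of enolate deprotonates the β-diketone as it forms, which stops further acylation, and the phenoxide leaving group stays in the molecule as the free phenol.

Step 2
Reactants: 4 ethyl (E)-3-ethoxyacrylate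
Product: 5 (E)-3-ethoxyacrylic acid
Conditions: 2 M NaOH, H2O, reflux; then HCl to pH 3, 0 °C
Reagents that add atoms: sodium hydroxide, [Na+].[OH-]
Why: Ester saponification. The vinylogous carbonate is stable to aqueous base and the alkene geometry is not touched; cold, brief acidification protects the enol ether.

Step 3
Reactants: 5 (E)-3-ethoxyacrylic acid; 3 1-(2-hydroxyphenyl)-7-phenylheptane-3,5-dione
Product: 7 2-(3,5-dioxo-7-phenylheptyl)phenyl (E)-3-ethoxyacrylate, via (E)-3-ethoxyacryloyl chloride 6 (not isolated)
Conditions: 5, (COCl)2, DMF (cat.), CH2Cl2, 0 °C → rt, evaporate; then 3, pyridine, CH2Cl2, 0 °C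
Reagents that add atoms: none
Why: Acid chloride formation under Vilsmeier catalysis, then pyridine-mediated O-acylation of the phenol. The acyclic β-diketone is a chelated enol of low nucleophilicity and should be left alone, as in the esterification of phenolic β-diketones of the curcumin type.

Step 4
Reactants: 7 2-(3,5-dioxo-7-phenylheptyl)phenyl (E)-3-ethoxyacrylate
Product: 9 1-[2,4-dihydroxy-3-(2-hydroxybenzyl)phenyl]-3-phenylpropan-1-one, via triketone 8 (not isolated)
Conditions: 7 added slowly to LiN(iPr)2 (3.3 equiv), THF (0.02 M), −78 → 0 °C; then EtOH, 60 °C; 1 M HCl
Reagents that add atoms: none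
Why: Proposed new method: the first equivalent of amide gives the diketonate and a second removes an α'-proton; only the C3' carbanion can reach the aryl ester carbonyl through a six-membered transition state, so the 3-ethoxyacryloyl group moves from the ring C oxygen to C3' (C3'–C4' bond) and triketone 8 is released as its enolate beside the phenoxide, the closest known reaction being the Baker–Venkataraman O-to-C acyl transfer, here run on a β-diketone dianion instead of a ketone enolate. The Cα carbanion on the other arm would need a ten-membered transition state and conjugate attack of C3' on C6' an eight-membered one, so the tether secures both the choice of arm and attack at the carbonyl carbon; the two dianions can interconvert by proton exchange and should drain through the C3' channel. The third equivalent of base is taken up by the newly formed, more acidic triketone. After ethanol is added and the mixture is warmed, the doubly activated C1' of the triketone enolate adds to C6' of the β-ethoxy enone in its s-trans conformation and ethoxide leaves (6-endo-trig addition–elimination, C1'–C6' bond, closure of six-membered ring A), as in the known cyclisation of β-polycarbonyl chains onto β-alkoxy enones. Two enolisations of the resulting cyclohexenedione give the 1,3-dihydroxyarene without any change of oxidation level, and the gain of aromaticity should make the sequence irreversible. Should the C2' enol oxygen add to C6' first, the 4-pyranone so formed is expected to be reopened at C6' by ethoxide and to reach the same arene. No stereocentre is formed.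

Step 5
Reactants: 9 1-[2,4-dihydroxy-3-(2-hydroxybenzyl)phenyl]-3-phenylpropan-1-one
Product: 10 1-{4-(benzyloxy)-3-[2-(benzyloxy)benzyl]-2-hydroxyphenyl}-3-phenylpropan-1-one
Conditions: BnBr (2.2 equiv), K2CO3, acetone, reflux
Reagents that add atoms: benzyl bromide, BrCc1ccccc1
Why: Williamson etherification. The C2' hydroxyl is held in a hydrogen bond to the ketone and shielded by two ortho substituents, so carbonate and a limited amount of benzyl bromide should alkylate only the C4' and ring C phenols, as is general for 2,4-dihydroxyaryl ketones.

Step 6
Reactants: 10 1-{4-(benzyloxy)-3-[2-(benzyloxy)benzyl]-2-hydroxyphenyl}-3-phenylpropan-1-one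
Product: 11 1-{4-(benzyloxy)-3-[2-(benzyloxy)benzyl]-2-methoxyphenyl}-3-phenylpropan-1-one
Conditions: MeI (excess), K2CO3, DMF, 50 °C
Reagents that add atoms: iodomethane, CI
Why: Williamson O-methylation of the remaining chelated phenol under more forcing conditions (polar aprotic solvent, small electrophile). Carbonate is too weak to enolise the ketone, so C-methylation is not expected.

Step 7
Reactants: 11 1-{4-(benzyloxy)-3-[2-(benzyloxy)benzyl]-2-methoxyphenyl}-3-phenylpropan-1-one
Product: 12 1-[4-hydroxy-3-(2-hydroxybenzyl)-2-methoxyphenyl]-3-phenylpropan-1-one
Conditions: H2 (1 atm), 10% Pd/C, EtOAc, rt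
Reagents that add atoms: none
Why: Catalytic hydrogenolysis of the two aryl benzyl ethers. The aryl alkyl ketone, the methyl ether and the diarylmethane should survive at atmospheric pressure in a neutral solvent if the reaction is stopped at full debenzylation.

## Compound list

1 | 4-phenylbutan-2-one | CC(=O)CCc1ccccc1 | starting material
2 | 3,4-dihydrocoumarin (chroman-2-one) | O=C1CCc2ccccc2O1 | starting material
3 | 1-(2-hydroxyphenyl)-7-phenylheptane-3,5-dione | O=C(CCc1ccccc1)CC(=O)CCc1ccccc1O | intermediate
4 | ethyl (E)-3-ethoxyacrylate | CCO/C=C/C(=O)OCC | starting material
5 | (E)-3-ethoxyacrylic acid | CCO/C=C/C(=O)O | intermediate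
6 | (E)-3-ethoxyacryloyl chloride (formed in the flask, not isolated) | CCO/C=C/C(=O)Cl | intermediate
7 | 2-(3,5-dioxo-7-phenylheptyl)phenyl (E)-3-ethoxyacrylate | CCO/C=C/C(=O)Oc1ccccc1CCC(=O)CC(=O)CCc1ccccc1 | intermediate
8 | (E)-1-ethoxy-4-(2-hydroxybenzyl)-9-phenylnon-1-ene-3,5,7-trione (racemic, formed as its enolate, not isolated) | CCO/C=C/C(=O)C(Cc1ccccc1O)C(=O)CC(=O)CCc1ccccc1 | intermediate
9 | 1-[2,4-dihydroxy-3-(2-hydroxybenzyl)phenyl]-3-phenylpropan-1-one | O=C(CCc1ccccc1)c1ccc(O)c(Cc2ccccc2O)c1O | intermediate
10 | 1-{4-(benzyloxy)-3-[2-(benzyloxy)benzyl]-2-hydroxyphenyl}-3-phenylpropan-1-one | O=C(CCc1ccccc1)c1ccc(OCc2ccccc2)c(Cc2ccccc2OCc2ccccc2)c1O | intermediate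
11 | 1-{4-(benzyloxy)-3-[2-(benzyloxy)benzyl]-2-methoxyphenyl}-3-phenylpropan-1-one | COc1c(C(=O)CCc2ccccc2)ccc(OCc2ccccc2)c1Cc1ccccc1OCc1ccccc1 | intermediate
12 | 1-[4-hydroxy-3-(2-hydroxybenzyl)-2-methoxyphenyl]-3-phenylpropan-1-one | COc1c(C(=O)CCc2ccccc2)ccc(O)c1Cc1ccccc1O | target

## Step count and risk

Total steps: 7. Longest linear sequence: 6 (steps 1, 3, 4, 5, 6, 7 from 1 and 2; equally steps 2, 3, 4, 5, 6, 7 from 4).

**Step 4 (key step).**
- What may go wrong: the aryl ester may be cleaved by intermolecular attack before the weakly acidic C3' position is deprotonated, which would return 3. Ring closure may also go through the enol oxygen to a 4-pyranone that is not reopened under the reaction conditions. Both follow from the need to generate a dianion next to a reactive aryl ester and from the ambident character of the triketone enolate.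
- Fallback (known chemistry, sets out from 2, uses 4, returns at 9): the tether is replaced by a chain with only one enolisable arm. Crossed Claisen acylation of the lithium enolate of commercial (E)-4-phenylbut-3-en-2-one with 2 would give (1E)-7-(2-hydroxyphenyl)-1-phenylhept-1-ene-3,5-dione F1. Its styryl arm has no α'-hydrogen, so excess LiN(iPr)2 can form only the C3' carbanion. Hauser–Harris-type Claisen acylation of this polyanion at the ester carbonyl of 4 would give (1E,8E)-1-ethoxy-4-(2-hydroxybenzyl)-9-phenylnona-1,8-diene-3,5,7-trione F2. Base-mediated closure of C1' onto C6' with loss of the ethoxy group would give the chalcone (E)-1-[2,4-dihydroxy-3-(2-hydroxybenzyl)phenyl]-3-phenylprop-2-en-1-one F3. Hydrogenation of the enone double bond (H2, Pd/C, EtOAc) would give 9.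

**Step 1.**
- What may go wrong: the enolate may act as a base toward the lactone α-position instead of as a nucleophile. This would lead to ring-opening of the lactone enolate and oligomerisation. Partial equilibration to the more substituted enolate during the slow acylation is a second concern.
- Fallback (sets out from 1, returns at 3): the C–C bond is made by alkylation instead of acylation. Claisen condensation of 1 with ethyl acetate (NaH, THF) would give 6-phenylhexane-2,4-dione F4. Its dianion (LiN(iPr)2, 2.2 equiv), formed at the methyl terminus, would be alkylated with commercial 2-(benzyloxy)benzyl bromide to give 1-[2-(benzyloxy)phenyl]-7-phenylheptane-3,5-dione F5. Hydrogenolysis (H2, Pd/C) would give 3.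

**Step 5.**
- What may go wrong: alkylation may spill over to the chelated C2' oxygen, or stop short at the hindered C4' oxygen next to the benzyl group, so that a mixture of partly and fully benzylated material results.
- Fallback (sets out from 9, returns at 10): selectivity is moved from the alkylation to a dealkylation. Exhaustive benzylation (BnBr excess, K2CO3, DMF, 80 °C) would give 1-{2,4-bis(benzyloxy)-3-[2-(benzyloxy)benzyl]phenyl}-3-phenylpropan-1-one F6. The benzyl ether ortho to the ketone would then be removed selectively by chelation-assisted cleavage with MgBr2·OEt2 (toluene/Et2O, reflux) to give 10.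

**Step 7.**
- What may go wrong: the aryl ketone may be reduced to the benzylic alcohol and on to the methylene while the more hindered benzyl ether is still being cleaved.
- Fallback (sets out from 9, returns at 12): acid-labile protection replaces hydrogenolysis. The two non-chelated phenols would be protected with MOMCl and iPr2NEt (CH2Cl2, 0 °C) to give 1-{2-hydroxy-4-(methoxymethoxy)-3-[2-(methoxymethoxy)benzyl]phenyl}-3-phenylpropan-1-one F7. Methylation (MeI, K2CO3, DMF) would give 1-{2-methoxy-4-(methoxymethoxy)-3-[2-(methoxymethoxy)benzyl]phenyl}-3-phenylpropan-1-one F8. Mild acid methanolysis (HCl, MeOH, 40 °C) would give 12.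

## Further compounds

F1 | step 4 | (1E)-7-(2-hydroxyphenyl)-1-phenylhept-1-ene-3,5-dione | O=C(/C=C/c1ccccc1)CC(=O)CCc1ccccc1O
F2 | step 4 | (1E,8E)-1-ethoxy-4-(2-hydroxybenzyl)-9-phenylnona-1,8-diene-3,5,7-trione | CCO/C=C/C(=O)C(Cc1ccccc1O)C(=O)CC(=O)/C=C/c1ccccc1
F3 | step 4 | (E)-1-[2,4-dihydroxy-3-(2-hydroxybenzyl)phenyl]-3-phenylprop-2-en-1-one | O=C(/C=C/c1ccccc1)c1ccc(O)c(Cc2ccccc2O)c1O
F4 | step 1 | 6-phenylhexane-2,4-dione | CC(=O)CC(=O)CCc1ccccc1
F5 | step 1 | 1-[2-(benzyloxy)phenyl]-7-phenylheptane-3,5-dione | O=C(CCc1ccccc1)CC(=O)CCc1ccccc1OCc1ccccc1
F6 | step 5 | 1-{2,4-bis(benzyloxy)-3-[2-(benzyloxy)benzyl]phenyl}-3-phenylpropan-1-one | O=C(CCc1ccccc1)c1ccc(OCc2ccccc2)c(Cc2ccccc2OCc2ccccc2)c1OCc1ccccc1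
F7 | step 7 | 1-{2-hydroxy-4-(methoxymethoxy)-3-[2-(methoxymethoxy)benzyl]phenyl}-3-phenylpropan-1-one | COCOc1ccc(C(=O)CCc2ccccc2)c(O)c1Cc1ccccc1OCOC
F8 | step 7 | 1-{2-methoxy-4-(methoxymethoxy)-3-[2-(methoxymethoxy)benzyl]phenyl}-3-phenylpropan-1-one | COCOc1ccc(C(=O)CCc2ccccc2)c(OC)c1Cc1ccccc1OCOC
A1 | alternative 1 | 1-{4-(benzyloxy)-3-[2-(benzyloxy)benzyl]-2-methoxyphenyl}-3-phenylprop-2-yn-1-one | COc1c(C(=O)C#Cc2ccccc2)ccc(OCc2ccccc2)c1Cc1ccccc1OCc1ccccc1
A2 | alternative 1 | 1-(benzyloxy)-2-[2-(benzyloxy)benzyl]-4-iodo-3-methoxybenzene | COc1c(I)ccc(OCc2ccccc2)c1Cc1ccccc1OCc1ccccc1
A3 | alternative 1 | phenylacetylene | C#Cc1ccccc1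
A4 | alternative 1 | carbon monoxide | [C-]#[O+]
A5 | alternative 2 | 2-[2-(benzyloxy)benzyl]-3-[(triisopropylsilyl)oxy]phenol | CC(C)[Si](Oc1cccc(O)c1Cc1ccccc1OCc1ccccc1)(C(C)C)C(C)C
A6 | alternative 2 | cyclobut-2-en-1-one | O=C1CC=C1
A7 | alternative 2 | ({3-[2-(benzyloxy)phenyl]prop-1-yn-1-yl}oxy)triisopropylsilane | CC(C)[Si](OC#CCc1ccccc1OCc1ccccc1)(C(C)C)C(C)C
A8 | alternative 3 | 1-{3-[2-(benzyloxy)benzyl]-4-hydroxy-2-methoxyphenyl}-3-phenylpropan-1-one | COc1c(C(=O)CCc2ccccc2)ccc(O)c1Cc1ccccc1OCc1ccccc1
A9 | alternative 3 | ({3-[2-(benzyloxy)benzyl]-4,4-dimethoxybuta-1,3-dien-2-yl}oxy)trimethylsilane | COC(OC)=C(Cc1ccccc1OCc1ccccc1)C(=C)O[Si](C)(C)C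
A10 | alternative 3 | 5-phenylpent-1-yn-3-one | C#CC(=O)CCc1ccccc1
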